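The easy step comes first: a flask that has stopped rising gains nothing from waiting, so I ask how far its target still has to climb.

the same everywhere: substrate 0.050 M

| run | partner | second reagent | temperature | remark | time |
|---|---|---|---|---|---|
| east | 0.090 M | 0.055 M | 25 °C | the very flask that is asked about, followed so far |  |
| south | 0.090 M | 0.055 M | 20 °C | run made earlier |  |
| flask | 0.0900 M | 0.0550 M | 25 °C |  | 5.0 d |

| run | time / d | target / % | substrate / % |
|---|---|---|---|
| east | 0.333 | 35.5 | 0 |
| east | 0.500 | 41.1 | 0 |
| east | 0.833 | 47.3 | 0 |
| east | 1.04 | 50.1 | 0 |
| east | 1.67 | 54.1 | 0.5 |
| east | 2.50 | 53.7 | 0 |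
| east | 4.00 | 55.8 | 0 |
| south | 0.333 | 25.0 | 3.2 |
| south | 0.500 | 33.3 | 0 |
| south | 0.833 | 39.9 | 1.8 |
| south | 1.04 | 42.8 | 0 |
| south | 1.67 | 48.7 | 0 |
| south | 2.50 | 51.1 | 0.8 |
| south | 4.00 | 54.8 | 0.4 |

(each reading ± 1 percentage point)

- target taken out counts as made
- the earlier runs were read with a standard deviation of 1 percentage point
- additions bring no volume worth counting

- blue: change nothing and wait 40 h more
- grey: at 5.0 d take out 90 % of the target then present, then wait 40 h
- red: at 5.0 d raise the temperature by 15 K, then wait 40 h
- teal: at 5.0 d add partner, 100 % of the amount charged, then wait 40 h

- target, in percent of the substrate first charged, at 5.0 d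
- what to do for the largest gain in target; "none" if nothing gains more than 2 percentage points (blue / grey / red / teal / none)
- target present, with what was taken out counted in, in percent of the substrate first charged, after blue
- target present, with what was taken out counted in, in percent of the substrate first charged, after grey

In the east run, which is this flask followed so far, the substrate already reads 0 % at 0.333 d, yet the target goes on from 35.5 % to 55.8 % at 4.00 d. So the substrate's own time lies under the first reading, and two times remain to compare: how long the climb takes to halve what it still owes, and how long the flask has for that.

I replace the end of the curve by its mean, 54.8 % from the last two readings. The gap to that level is 19 percentage points at 0.333 d and 4.6 points at 1.04 d, while the next gap, 0.65 points, lies under the scatter of 1 point. From the two clear gaps I get 0.345 d as the half-time of the climb, the time in which the gap to the level halves.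

Between 1.04 d and 5.0 d the flask has 11.5 such half-times, so the gap shrinks to 0.0016 points, less than the 2 points an option must bring. The south run at 20 °C ends 1 point below the east run, and the substrate reads 0 %, so I see no sign that heating, taking out target or adding partner lifts the level. My own figures are 54.8 % for now and after blue and grey, and my choice is none.

The forecast says 55.5 %, none, 55.5 % and 55.5 %, which is above my level but the same choice. It concludes that “waiting, heating, removing target or adding partner gains nothing”.

The flask gives 56.8 %, with 56.9 % after blue and 56.9 % after grey. The choice is none: the gains are 0.14 points for blue, grey and teal and 0.2 points for red, under the bar. Of the substrate, the limiting reagent, 0 % is left.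

    substrate + partner → intermediate (k = 5.86 M⁻¹ h⁻¹, Ea = 76.0 kJ mol⁻¹)
    second reagent + intermediate → target (k = 6.35 M⁻¹ h⁻¹, Ea = 69.0 kJ mol⁻¹)
    substrate + second reagent → side product (k = 8.56 M⁻¹ h⁻¹, Ea = 60.0 kJ mol⁻¹)
    (constants at 25 °C)

At 5.00 d the flask holds 0.200 % of intermediate, more than my gap of 0.0016 points but under the bar, so the gap I reckoned with one mean half-time of 0.345 d falls short of that amount by less than the bar. The neighbour charged with 0.093 M of second reagent still has 0.0430 M of it at 5.00 d; at that amount the step from intermediate to target alone gives a half-time of 0.106 d, shorter than my 0.345 d, which makes 47.2 such half-times in 5.0 d. That neighbour holds 0 % of intermediate at 5.00 d, with 42.3 % of target.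

(All runs are calculated with constants of no real substance; noise was put on by code.)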